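**Retrosynthetic overview**

1. Numbering (germacranolide): carbocycle C1–C10; O11 is the ether bridge C5–O–C10; lactone O6–C12(=O)–C11(=C13)–C7; C14 is the methyl on C10; C15 is the ester carbon on C4; the acyl group sits on O8.
2. Enabling feature: C5 is bonded to the bridging oxygen O11 and to C4, the α-carbon of the C3=C4–C15 acrylate. O11–C5–C4(=C3)–CO2Me is therefore the retron of an oxocarbenium + alkynoate + iodide coupling (β-iodo Morita–Baylis–Hillman / halo-Prins). Because O11 also holds C10, the C4–C5 bond can be closed across the oxepane ring (O11, C5–C10); a 10-membered carbocyclisation becomes a 7-membered closure and C10 dictates C5.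
3. Disconnections (backwards): C3–H ⇐ C3–I; C4–C5 and O11–C5 ⇐ C5 aldehyde + C10–OSiEt3 + C3≡C4–CO2Me + Me3SiI in one operation; O8 acyl ⇐ Mitsunobu inversion with the acid (from (R)-lactic acid); C7–C8 ⇐ Barbier allylation of a C8 aldehyde (from geraniol, C10 by Sharpless epoxidation) with a 3-(bromomethyl)butenolide (C6 from (S)-but-3-ene-1,2-diol).
4. Ring order: butenolide (ring-closing metathesis) → α-methylene-γ-lactone (Barbier allylation) → oxepane (O11–C5), then oxepene plus 10-membered carbocycle (C4–C5), the last two in the key step.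

Key step: step 18

Remark: the C3=C4 double bond carries no descriptor in the SMILES and is taken as the only isomer the seven-membered oxepene allows (C2 and C5 cis).

**Route**

Step 1
Reactants: 1 (R)-lactic acid
Product: 2 (2R,5R)-2-tert-butyl-5-methyl-1,3-dioxolan-4-one
Conditions: t-BuCHO, TsOH·H2O (cat.), H2SO4 (cat.), pentane, reflux, Dean–Stark; crystallisation of the cis isomer
Reagents that add atoms: pivalaldehyde, CC(C)(C)C=O
Why: Acid-catalysed acetalisation with water removal; the lactic acid centre sets the acetal centre through the thermodynamic preference for the cis-2,5-disubstituted dioxolanone, which is purified by crystallisation.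

Step 2
Reactants: 2 (2R,5R)-2-tert-butyl-5-methyl-1,3-dioxolan-4-one
Product: 4 (2R,5S)-2-tert-butyl-5-(1-hydroxyethyl)-5-methyl-1,3-dioxolan-4-one (carbinol epimers), via lithium enolate 3 (not isolated)
Conditions: LDA, THF, −78 °C; then MeCHO, −78 °C; AcOH quench
Reagents that add atoms: acetaldehyde, CC=O
Why: Aldol addition of the dioxolanone enolate (self-regeneration of the stereocentre): the acetal tert-butyl group shields one face, so acetaldehyde adds anti to it and the quaternary centre is formed in the sense that becomes 2S in acid 6.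

Step 3
Reactants: 4 (2R,5S)-2-tert-butyl-5-(1-hydroxyethyl)-5-methyl-1,3-dioxolan-4-one
Product: 5 (2R,5S)-2-tert-butyl-5-ethenyl-5-methyl-1,3-dioxolan-4-one
Conditions: Martin sulfurane, CH2Cl2, 0 °C → rt
Reagents that add atoms: none
Why: Dehydration of the secondary alcohol through its alkoxysulfonium salt (E2 elimination); the neighbouring carbon is quaternary, so only the methyl hydrogens can be lost and the vinyl group results.

Step 4
Reactants: 5 (2R,5S)-2-tert-butyl-5-ethenyl-5-methyl-1,3-dioxolan-4-one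
Product: 6 (S)-2-hydroxy-2-methylbut-3-enoic acid
Conditions: LiOH, THF/H2O, 0 °C → rt; acidic work-up (1 M HCl)
Reagents that add atoms: lithium hydroxide, [Li+].[OH-]
Why: Saponification of the acetal ester with loss of pivalaldehyde from the hemiacetal; the quaternary centre is not touched.

Step 5
Reactants: 7 geraniol
Product: 8 (2S,3S)-2,3-epoxygeraniol
Conditions: Ti(OiPr)4 (cat.), L-(+)-diethyl tartrate (cat.), t-BuOOH, 4 Å MS, CH2Cl2, −20 °C
Reagents that add atoms: tert-butyl hydroperoxide, CC(C)(C)OO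
Why: Sharpless asymmetric epoxidation; the titanium L-(+)-tartrate complex delivers oxygen to the face that gives the (2S,3S)-epoxide, which fixes the future C10.

Step 6
Reactants: 8 (2S,3S)-2,3-epoxygeraniol
Product: 9 (3S)-3,7-dimethyloct-6-ene-1,3-diol
Conditions: NaAlH2(OCH2CH2OCH3)2 (Red-Al), THF, 0 °C; Rochelle salt work-up
Reagents that add atoms: none
Why: Hydroxyl-directed reductive opening of the 2,3-epoxy alcohol; hydride is delivered from the alkoxyaluminate to C2, so the 1,3-diol forms and the tertiary C–O bond stays intact.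

Step 7
Reactants: 9 (3S)-3,7-dimethyloct-6-ene-1,3-diol
Product: 10 (3S)-3,7-dimethyl-1,3-bis(triethylsilyloxy)oct-6-ene
Conditions: Et3SiOTf (2.4 equiv), 2,6-lutidine, CH2Cl2, −78 → 0 °C
Reagents that add atoms: triethylsilyl trifluoromethanesulfonate, CC[Si](CC)(CC)OS(=O)(=O)C(F)(F)F
Why: O-silylation of both hydroxyls; the silyl triflate is needed for the tertiary alcohol.

Step 8
Reactants: 10 (3S)-3,7-dimethyl-1,3-bis(triethylsilyloxy)oct-6-ene
Product: 11 (4S)-4-methyl-4,6-bis(triethylsilyloxy)hexanal
Conditions: O3, pyridine (3 equiv), CH2Cl2, −78 °C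
Reagents that add atoms: ozone, [O-][O+]=O
Why: Ozonolysis of the only alkene; pyridine decomposes the carbonyl oxide so that the aldehyde forms directly, and the silyl ethers are inert.

Step 9
Reactants: 11 (4S)-4-methyl-4,6-bis(triethylsilyloxy)hexanal
Product: 12 (5S)-1,1-dibromo-5-methyl-5,7-bis(triethylsilyloxy)hept-1-ene
Conditions: CBr4, PPh3, Et3N, CH2Cl2, 0 °C
Reagents that add atoms: carbon tetrabromide, BrC(Br)(Br)Br
Why: First stage of the Corey–Fuchs reaction (Wittig-type olefination with the dibromomethylene ylide); triethylamine protects the silyl ethers from acid.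

Step 10
Reactants: 12 (5S)-1,1-dibromo-5-methyl-5,7-bis(triethylsilyloxy)hept-1-ene
Product: 14 methyl (6S)-6-methyl-6,8-bis(triethylsilyloxy)oct-2-ynoate, via lithium acetylide 13 (not isolated)
Conditions: n-BuLi (2.1 equiv), THF, −78 °C; then ClCO2Me, −78 → 0 °C
Reagents that add atoms: methyl chloroformate, COC(=O)Cl
Why: Second stage of the Corey–Fuchs reaction (dehydrobromination and bromine–lithium exchange to the acetylide), followed by C-acylation with the chloroformate.

Step 11
Reactants: 14 methyl (6S)-6-methyl-6,8-bis(triethylsilyloxy)oct-2-ynoate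
Product: 16 methyl (6S)-6-methyl-8-oxo-6-(triethylsilyloxy)oct-2-ynoate, via alkoxysulfonium chloride 15 (not isolated)
Conditions: (COCl)2, DMSO, CH2Cl2, −78 → −30 °C; then Et3N, −78 → 0 °C
Reagents that add atoms: none
Why: Swern oxidation with in situ cleavage of the primary triethylsilyl ether, a known chemoselective oxidative desilylation that leaves hindered (here tertiary) silyl ethers in place.

Step 12
Reactants: 17 (2S)-but-3-ene-1,2-diol
Product: 18 (2S)-1-(triethylsilyloxy)but-3-en-2-ol
Conditions: Et3SiCl (1.0 equiv), imidazole, CH2Cl2, −78 → −20 °C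
Reagents that add atoms: chlorotriethylsilane, CC[Si](Cl)(CC)CC
Why: Selective silylation of the primary hydroxyl at low temperature (steric differentiation of primary and secondary alcohol).

Step 13
Reactants: 18 (2S)-1-(triethylsilyloxy)but-3-en-2-ol; 19 2-(bromomethyl)acrylic acid
Product: 20 (2S)-1-(triethylsilyloxy)but-3-en-2-yl 2-(bromomethyl)acrylate
Conditions: DCC, DMAP (5 mol %), CH2Cl2, −10 °C
Reagents that add atoms: none
Why: Steglich esterification of the secondary allylic alcohol; low temperature and little DMAP limit attack of the pyridine on the allylic bromide.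

Step 14
Reactants: 20 (2S)-1-(triethylsilyloxy)but-3-en-2-yl 2-(bromomethyl)acrylate
Product: 21 (5S)-3-(bromomethyl)-5-[(triethylsilyloxy)methyl]furan-2(5H)-one
Conditions: second-generation Grubbs catalyst (5 mol %), CH2Cl2, 40 °C
Reagents that add atoms: none
Why: Ring-closing metathesis of the 2-substituted acrylate with the vinyl group gives the butenolide; the base-free conditions leave the epimerisable γ-centre (C6) untouched.

Step 15
Reactants: 21 (5S)-3-(bromomethyl)-5-[(triethylsilyloxy)methyl]furan-2(5H)-one; 16 methyl (6S)-6-methyl-8-oxo-6-(triethylsilyloxy)oct-2-ynoate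
Product: 23 methyl (6S,8S)-8-hydroxy-6-methyl-8-[(2S,3R)-4-methylidene-5-oxo-2-{[(triethylsilyl)oxy]methyl}oxolan-3-yl]-6-(triethylsilyloxy)oct-2-ynoate, via allylzinc bromide 22 (not isolated)
Conditions: Zn dust (activated), THF, 0 °C → rt; AcOH then pH 7 buffer
Reagents that add atoms: none
Why: Barbier allylation (2-alkoxycarbonylallyl type): the allylzinc reacts at its γ-carbon C7 anti to the C6 substituent (7R, trans lactone) and, as an E-configured cyclic allylmetal in a Zimmerman–Traxler chair with the aldehyde residue equatorial, is expected to give the 8S carbinol, the C8 epimer of the target, which step 16 inverts.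

Step 16
Reactants: 23 methyl (6S,8S)-8-hydroxy-6-methyl-8-[(2S,3R)-4-methylidene-5-oxo-2-{[(triethylsilyl)oxy]methyl}oxolan-3-yl]-6-(triethylsilyloxy)oct-2-ynoate; 6 (S)-2-hydroxy-2-methylbut-3-enoic acid
Product: 24 methyl (6S,8R)-8-{[(2S)-2-hydroxy-2-methylbut-3-enoyl]oxy}-6-methyl-8-[(2S,3R)-4-methylidene-5-oxo-2-{[(triethylsilyl)oxy]methyl}oxolan-3-yl]-6-(triethylsilyloxy)oct-2-ynoate
Conditions: PPh3, DIAD (betaine pre-formed), toluene, 0 °C → rt
Reagents that add atoms: none
Why: Mitsunobu esterification, an SN2 displacement of the oxyphosphonium group by the carboxylate with inversion (8S → 8R); pre-forming the betaine keeps free phosphine away from the ynoate and the methylene lactone, and the tertiary alcohols do not react.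

Step 17
Reactants: 24 methyl (6S,8R)-8-{[(2S)-2-hydroxy-2-methylbut-3-enoyl]oxy}-6-methyl-8-[(2S,3R)-4-methylidene-5-oxo-2-{[(triethylsilyl)oxy]methyl}oxolan-3-yl]-6-(triethylsilyloxy)oct-2-ynoate
Product: 26 methyl (6S,8R)-8-[(2S,3R)-2-formyl-4-methylidene-5-oxooxolan-3-yl]-8-{[(2S)-2-hydroxy-2-methylbut-3-enoyl]oxy}-6-methyl-6-(triethylsilyloxy)oct-2-ynoate, via alkoxysulfonium chloride 25 (not isolated)
Conditions: (COCl)2, DMSO, CH2Cl2, −78 → −30 °C; then Et3N, −78 °C
Reagents that add atoms: none
Why: Swern oxidation with in situ cleavage of the primary triethylsilyl ether; the tertiary C10 silyl ether and the tertiary alcohol survive, and the cold amine quench limits epimerisation of the α-acyloxy aldehyde at C6.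

Step 18
Reactants: 26 methyl (6S,8R)-8-[(2S,3R)-2-formyl-4-methylidene-5-oxooxolan-3-yl]-8-{[(2S)-2-hydroxy-2-methylbut-3-enoyl]oxy}-6-methyl-6-(triethylsilyloxy)oct-2-ynoate
Product: 28 methyl (5R,6S,7R,8R,10S)-5,10-epoxy-8-{[(2S)-2-hydroxy-2-methylbut-3-enoyl]oxy}-3-iodogermacra-3,11(13)-dien-12,6-olid-15-oate, via cyclic α-iodo ether 27 (not isolated)
Conditions: Me3SiI (1.5 equiv), 2,6-di-tert-butyl-4-methylpyridine (0.3 equiv), CH2Cl2 (0.005 M), −78 → −20 °C; then Et3N, aq. NaHCO3/Na2S2O3
Reagents that add atoms: iodotrimethylsilane, C[Si](C)(C)I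
Why: Proposed new method: Me3SiI silylates the C5 aldehyde, the C10 silyl ether oxygen adds to it (7-exo-trig, as in the silyl-modified Sakurai condensation of an aldehyde with a silyl ether) and loss of Et3SiOSiMe3 gives the oxepanyl oxocarbenium iodide/α-iodo ether 27; iodide then adds to C3 of the ynoate while its α-carbon C4 (the iodo-allenolate carbon) bonds to C5 in an anti addition across the alkyne. The closest known reaction types are the iodide-triggered allenolate aldol of alkynoates with aldehydes (β-iodo Morita–Baylis–Hillman reaction, Me3SiI or TiCl4/Bu4NI) and the alkyne halo-Prins cyclisation; their intramolecular use on an oxocarbenium carbon across a medium ring is new. The C4–C5 bond closes the oxepene as a 7-membered ring that is endo to both the C5=O11 oxocarbenium and the alkyne, and because it runs across the oxepane it completes the 10-membered carbocycle at the same time. The new stereocentre C5 is dictated by C10: the chain on C10 can reach only the face of the oxocarbenium on its own side of the one-atom O11 bridge (5R), and the ring together with the anti addition forces C2 and C5 cis on C3=C4. The step needs iodide to attack the ynoate and not the α-methylene lactone (the sp-hybridised acceptor is the more electrophilic, and an HI adduct of the lactone would be returned by the Et3N quench) and O11–C5 formation to precede 5-exo oxa-Michael addition of O10 to the ynoate, which is secured by keeping O10 as its silyl ether until the aldehyde consumes it; high dilution and low temperature suppress oligomeric acetals and ionisation of the tertiary C10–O bond.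

Step 19
Reactants: 28 methyl (5R,6S,7R,8R,10S)-5,10-epoxy-8-{[(2S)-2-hydroxy-2-methylbut-3-enoyl]oxy}-3-iodogermacra-3,11(13)-dien-12,6-olid-15-oate
Product: 29 CNP0325750.1, methyl (5R,6S,7R,8R,10S)-5,10-epoxy-8-{[(2S)-2-hydroxy-2-methylbut-3-enoyl]oxy}germacra-3,11(13)-dien-12,6-olid-15-oate
Conditions: Zn dust, AcOH, THF, 0 °C → rt
Reagents that add atoms: none
Why: Reductive removal of the vinylogous α-iodo ester iodine (zinc insertion into the activated C–I bond, then protonation) with retention of the ring-locked alkene; the methylene lactone and the esters are not expected to be reduced under these conditions.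

**Compound list**

1 | (R)-lactic acid | C[C@@H](O)C(=O)O | starting material
2 | (2R,5R)-2-tert-butyl-5-methyl-1,3-dioxolan-4-one | C[C@H]1O[C@@H](C(C)(C)C)OC1=O | intermediate
3 | lithium enolate of 2 | CC1=C([O-])O[C@H](C(C)(C)C)O1.[Li+] | intermediate
4 | (2R,5S)-2-tert-butyl-5-(1-hydroxyethyl)-5-methyl-1,3-dioxolan-4-one (carbinol centre as a mixture, removed in step 3) | C[C@@]1(C(C)O)O[C@@H](C(C)(C)C)OC1=O | intermediate
5 | (2R,5S)-2-tert-butyl-5-ethenyl-5-methyl-1,3-dioxolan-4-one | C[C@@]1(C=C)O[C@@H](C(C)(C)C)OC1=O | intermediate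
6 | (S)-2-hydroxy-2-methylbut-3-enoic acid | C=C[C@](C)(O)C(=O)O | intermediate
7 | geraniol, (2E)-3,7-dimethylocta-2,6-dien-1-ol | CC(C)=CCC/C(C)=C/CO | starting material
8 | (2S,3S)-2,3-epoxygeraniol | OC[C@@H]1O[C@@]1(C)CCC=C(C)C | intermediate
9 | (3S)-3,7-dimethyloct-6-ene-1,3-diol | OCC[C@](O)(C)CCC=C(C)C | intermediate
10 | (3S)-3,7-dimethyl-1,3-bis(triethylsilyloxy)oct-6-ene | CC[Si](CC)(CC)OCC[C@](O[Si](CC)(CC)CC)(C)CCC=C(C)C | intermediate
11 | (4S)-4-methyl-4,6-bis(triethylsilyloxy)hexanal | CC[Si](CC)(CC)OCC[C@](O[Si](CC)(CC)CC)(C)CCC=O | intermediate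
12 | (5S)-1,1-dibromo-5-methyl-5,7-bis(triethylsilyloxy)hept-1-ene | CC[Si](CC)(CC)OCC[C@](O[Si](CC)(CC)CC)(C)CCC=C(Br)Br | intermediate
13 | [(5S)-5-methyl-5,7-bis(triethylsilyloxy)hept-1-yn-1-yl]lithium | CC[Si](CC)(CC)OCC[C@](O[Si](CC)(CC)CC)(C)CCC#C[Li] | intermediate
14 | methyl (6S)-6-methyl-6,8-bis(triethylsilyloxy)oct-2-ynoate | CC[Si](CC)(CC)OCC[C@](O[Si](CC)(CC)CC)(C)CCC#CC(=O)OC | intermediate
15 | alkoxydimethylsulfonium chloride from 14 (on O8) | C[S+](C)OCC[C@](O[Si](CC)(CC)CC)(C)CCC#CC(=O)OC.[Cl-] | intermediate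
16 | methyl (6S)-6-methyl-8-oxo-6-(triethylsilyloxy)oct-2-ynoate | O=CC[C@](O[Si](CC)(CC)CC)(C)CCC#CC(=O)OC | intermediate
17 | (2S)-but-3-ene-1,2-diol | C=C[C@H](O)CO | starting material
18 | (2S)-1-(triethylsilyloxy)but-3-en-2-ol | C=C[C@H](O)CO[Si](CC)(CC)CC | intermediate
19 | 2-(bromomethyl)acrylic acid | C=C(CBr)C(=O)O | starting material
20 | (2S)-1-(triethylsilyloxy)but-3-en-2-yl 2-(bromomethyl)acrylate | C=C[C@@H](CO[Si](CC)(CC)CC)OC(=O)C(=C)CBr | intermediate
21 | (5S)-3-(bromomethyl)-5-[(triethylsilyloxy)methyl]furan-2(5H)-one | O=C1O[C@H](CO[Si](CC)(CC)CC)C=C1CBr | intermediate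
22 | allylzinc bromide from 21 | O=C1O[C@H](CO[Si](CC)(CC)CC)C=C1C[Zn]Br | intermediate
23 | methyl (6S,8S)-8-hydroxy-6-methyl-8-[(2S,3R)-4-methylidene-5-oxo-2-{[(triethylsilyl)oxy]methyl}oxolan-3-yl]-6-(triethylsilyloxy)oct-2-ynoate (8-epi alcohol) | COC(=O)C#CCC[C@](C)(O[Si](CC)(CC)CC)C[C@H](O)[C@@H]1[C@@H](CO[Si](CC)(CC)CC)OC(=O)C1=C | intermediate
24 | methyl (6S,8R)-8-{[(2S)-2-hydroxy-2-methylbut-3-enoyl]oxy}-6-methyl-8-[(2S,3R)-4-methylidene-5-oxo-2-{[(triethylsilyl)oxy]methyl}oxolan-3-yl]-6-(triethylsilyloxy)oct-2-ynoate | COC(=O)C#CCC[C@](C)(O[Si](CC)(CC)CC)C[C@@H](OC(=O)[C@@](C)(O)C=C)[C@@H]1[C@@H](CO[Si](CC)(CC)CC)OC(=O)C1=C | intermediate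
25 | alkoxydimethylsulfonium chloride from 24 (on the C5 oxygen) | COC(=O)C#CCC[C@](C)(O[Si](CC)(CC)CC)C[C@@H](OC(=O)[C@@](C)(O)C=C)[C@@H]1[C@@H](CO[S+](C)C)OC(=O)C1=C.[Cl-] | intermediate
26 | methyl (6S,8R)-8-[(2S,3R)-2-formyl-4-methylidene-5-oxooxolan-3-yl]-8-{[(2S)-2-hydroxy-2-methylbut-3-enoyl]oxy}-6-methyl-6-(triethylsilyloxy)oct-2-ynoate | COC(=O)C#CCC[C@](C)(O[Si](CC)(CC)CC)C[C@@H](OC(=O)[C@@](C)(O)C=C)[C@@H]1[C@@H](C=O)OC(=O)C1=C | intermediate
27 | cyclic α-iodo ether: oxepane ring (O11, C5–C10) closed by the O11–C5 bond, iodine on C5 (C5 not fixed, in equilibrium with the oxocarbenium iodide), ynoate chain on C10 still open | COC(=O)C#CCC[C@@]1(C)C[C@@H](OC(=O)[C@@](C)(O)C=C)[C@@H]2[C@H](OC(=O)C2=C)C(I)O1 | intermediate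
28 | methyl (5R,6S,7R,8R,10S)-5,10-epoxy-8-{[(2S)-2-hydroxy-2-methylbut-3-enoyl]oxy}-3-iodogermacra-3,11(13)-dien-12,6-olid-15-oate | C=C[C@](C)(O)C(=O)O[C@@H]1C[C@]2(C)CCC(I)=C(C(=O)OC)[C@@H](O2)[C@H]2OC(=O)C(=C)[C@@H]21 | intermediate
29 | CNP0325750.1, methyl (5R,6S,7R,8R,10S)-5,10-epoxy-8-{[(2S)-2-hydroxy-2-methylbut-3-enoyl]oxy}germacra-3,11(13)-dien-12,6-olid-15-oate | C=C[C@](C)(O)C(=O)O[C@@H]1C[C@]2(C)CCC=C(C(=O)OC)[C@@H](O2)[C@H]2OC(=O)C(=C)[C@@H]21 | target

**Step count**

Total: 19 steps. Longest linear sequence: 12 steps (geraniol 7 → 29: steps 5–11 and 15–19).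

**Steps most likely to fail**

Step 18. What may go wrong: 5-exo oxa-Michael attack of O10 on the ynoate, oligomeric acetal formation or ionisation of the tertiary C10–O bond may outrun the transannular C–C bond formation. The fallback uses known chemistry: the same bond is made by a Nozaki–Hiyama–Kishi macrocyclisation and the ether is closed afterwards. It sets out from aldehyde 11 and returns to the route at the target 29. Wittig olefination of 11 with methyl 2-iodo-2-(triphenylphosphoranylidene)acetate should give methyl (2Z,6S)-2-iodo-6-methyl-6,8-bis(triethylsilyloxy)oct-2-enoate F1. Swern oxidation as in step 11 should give the aldehyde F2. Indium-mediated Barbier allylation with 21 in THF/H2O (indium does not insert into the vinyl iodide) should give the 8S alcohol F3, and Mitsunobu esterification with 6 as in step 16 the 8R ester F4. Swern oxidation as in step 17 should give the aldehyde F5. CrCl2 with catalytic NiCl2 in DMSO/THF at high dilution should then close the 10-membered ring to the allylic alcohol F6; retention at the vinyl carbon keeps C2 and C5 cis, and Felkin–Anh addition anti to O6 should favour 5R. Camphorsulfonic acid in CH2Cl2 finally cleaves the tertiary silyl ether, and the C10 cation is trapped across the ring by the C5 hydroxyl (only the cis-bridged ether can form), which should give 29 without the iodide stage.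

Step 16. What may go wrong: elimination towards C7, or capture of the activated C8 by the lactone carbonyl, may compete with SN2 inversion at the hindered carbinol, and phosphine may add to the ynoate. The fallback replaces substitution by oxidation and reduction; it sets out from 23 and returns at 24. Dess–Martin oxidation (NaHCO3 buffer) should give the C8 ketone F7, which is used at once because its methylene lactone can isomerise into conjugation. Reduction with (S)-2-methyl-CBS-oxazaborolidine and catecholborane at −78 °C (reagent control, the ring-bearing C7 as the large group) should give the 8R alcohol F8. Yamaguchi esterification with 6 (2,4,6-trichlorobenzoyl chloride, Et3N, then DMAP) proceeds with retention and gives 24.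

Step 15. What may go wrong: facial or simple diastereoselection may erode, or the allylzinc may react at its α-carbon. The fallback changes the allylation to an open-transition-state mode; it sets out from 21 (with 16) and returns at 24. Stannylation of 21 with (Bu3Sn)2 and Pd(PPh3)4 (cat.) should give the allylstannane F9. Its BF3·OEt2-promoted addition to 16 at −78 °C passes through an open antiperiplanar transition state, which is syn-selective and should give the (7R,8R) alcohol F8 directly, still anti to the C6 substituent. Yamaguchi esterification with 6 then gives 24.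

Further compounds
F1 | step 18 | methyl (2Z,6S)-2-iodo-6-methyl-6,8-bis(triethylsilyloxy)oct-2-enoate | CC[Si](CC)(CC)OCC[C@](O[Si](CC)(CC)CC)(C)CC/C=C(\I)C(=O)OC
F2 | step 18 | methyl (2Z,6S)-2-iodo-6-methyl-8-oxo-6-(triethylsilyloxy)oct-2-enoate | O=CC[C@](O[Si](CC)(CC)CC)(C)CC/C=C(\I)C(=O)OC
F3 | step 18 | methyl (2Z,6S,8S)-8-hydroxy-2-iodo-6-methyl-8-[(2S,3R)-4-methylidene-5-oxo-2-{[(triethylsilyl)oxy]methyl}oxolan-3-yl]-6-(triethylsilyloxy)oct-2-enoate | COC(=O)/C(I)=C/CC[C@](C)(O[Si](CC)(CC)CC)C[C@H](O)[C@@H]1[C@@H](CO[Si](CC)(CC)CC)OC(=O)C1=C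
F4 | step 18 | methyl (2Z,6S,8R)-8-{[(2S)-2-hydroxy-2-methylbut-3-enoyl]oxy}-2-iodo-6-methyl-8-[(2S,3R)-4-methylidene-5-oxo-2-{[(triethylsilyl)oxy]methyl}oxolan-3-yl]-6-(triethylsilyloxy)oct-2-enoate | COC(=O)/C(I)=C/CC[C@](C)(O[Si](CC)(CC)CC)C[C@@H](OC(=O)[C@@](C)(O)C=C)[C@@H]1[C@@H](CO[Si](CC)(CC)CC)OC(=O)C1=C
F5 | step 18 | methyl (2Z,6S,8R)-8-[(2S,3R)-2-formyl-4-methylidene-5-oxooxolan-3-yl]-8-{[(2S)-2-hydroxy-2-methylbut-3-enoyl]oxy}-2-iodo-6-methyl-6-(triethylsilyloxy)oct-2-enoate | COC(=O)/C(I)=C/CC[C@](C)(O[Si](CC)(CC)CC)C[C@@H](OC(=O)[C@@](C)(O)C=C)[C@@H]1[C@@H](C=O)OC(=O)C1=C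
F6 | step 18 | methyl (5R,6S,7R,8R,10S)-5-hydroxy-8-{[(2S)-2-hydroxy-2-methylbut-3-enoyl]oxy}-10-(triethylsilyloxy)germacra-3,11(13)-dien-12,6-olid-15-oate (10-membered carbocycle, C2 and C5 cis on C3=C4) | COC(=O)/C1=C/CC[C@](C)(O[Si](CC)(CC)CC)C[C@@H](OC(=O)[C@@](C)(O)C=C)[C@@H]2[C@H](OC(=O)C2=C)[C@@H]1O
F7 | step 16 | methyl (6S)-6-methyl-8-[(2S,3S)-4-methylidene-5-oxo-2-{[(triethylsilyl)oxy]methyl}oxolan-3-yl]-8-oxo-6-(triethylsilyloxy)oct-2-ynoate | COC(=O)C#CCC[C@](C)(O[Si](CC)(CC)CC)CC(=O)[C@@H]1[C@@H](CO[Si](CC)(CC)CC)OC(=O)C1=C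
F8 | step 16 | methyl (6S,8R)-8-hydroxy-6-methyl-8-[(2S,3R)-4-methylidene-5-oxo-2-{[(triethylsilyl)oxy]methyl}oxolan-3-yl]-6-(triethylsilyloxy)oct-2-ynoate | COC(=O)C#CCC[C@](C)(O[Si](CC)(CC)CC)C[C@@H](O)[C@@H]1[C@@H](CO[Si](CC)(CC)CC)OC(=O)C1=C
F9 | step 15 | (5S)-3-[(tributylstannyl)methyl]-5-[(triethylsilyloxy)methyl]furan-2(5H)-one | O=C1O[C@H](CO[Si](CC)(CC)CC)C=C1C[Sn](CCCC)(CCCC)CCCC
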